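TBS = tert-butyldimethylsilyl; pin = pinacolato. The target is pyrrhoxanthinol, (3S,5R,6S,3′R) in carotenoid numbering.

## Retrosynthetic overview
1. Last C–C bond: Stille coupling at butenolide C3 (bromobutenolide 24 + vinylstannane 14), followed by global desilylation.
2. The butenolide is the last ring formed: Sonogashira coupling and 5-exo-dig lactonisation of terminal alkyne 20 with (E)-2,3-dibromoacrylic acid 22.
3. Polyene: Suzuki coupling of dienylboronate 19 with iododienyne 18. Both C7 units come from enynol 15, and the ring–alkyne bond comes from a Sonogashira coupling of triflate 10.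
4. Both end groups come from the one triflate 10. The oxirane is the second ring formed, by Sharpless epoxidation of allylic alcohol 11.
5. The carbocycle is formed first, by two one-carbon ring expansions (1,2-shifts, 4→5→6) of 3-silyloxycyclobutanone 2. 2-Diazopropane is used first (desymmetrising, sets C3/C3′), then diazoethane.

Assumption: the sense of induction of the new catalyst in step 2 cannot be predicted, so the ligand antipode that gives (S)-5 is the one used (both antipodes are made the same way from D- or L-pipecolic acid).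

## Route

Step 1
Reactants: 1 3-hydroxycyclobutan-1-one
Product: 2 3-[(TBS)oxy]cyclobutan-1-one
Conditions: TBSCl, imidazole, CH2Cl2, 0 °C to rt
Reagents that add atoms: tert-butyldimethylsilyl chloride, CC(C)(C)[Si](C)(C)Cl
Why: Standard Corey silylation masks the hydroxyl against O–H insertion by the diazoalkanes used next and creates no stereocentre, since 2 is still Cs-symmetric.

Step 2
Reactants: 2 3-[(TBS)oxy]cyclobutan-1-one; 3 acetone hydrazone
Product: 5 (4S)-4-[(TBS)oxy]-2,2-dimethylcyclopentan-1-one, via 2-diazopropane 4 (not isolated)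
Conditions: (i) 3, Ag2O, Et2O, −20 °C, cold vacuum transfer of 4 in Et2O; (ii) 2, Sc(OTf)3 (10 mol %), pipecolic-acid-derived N,N′-dioxide bis(2,6-diisopropylanilide) ligand (11 mol %), 4 Å MS, CH2Cl2, −78 °C, slow addition of 4
Reagents that add atoms: none
Why: Proposed new method: the chiral Sc(III)–N,N′-dioxide Lewis acid binds the carbonyl of Cs-symmetric 2, the diazo carbon adds anti to the OTBS group, and in the Sc-bound betaine only the rotamer holding one of the two enantiotopic ring CH2–C(O) bonds antiperiplanar to C–N2+ fits the chiral pocket, so the strain-driven 1,2-shift with loss of N2 (4→5 ring expansion) sets the carbinol centre (later C3 and C3′) as (S); the closest known reaction types are the Sc(OTf)3-catalysed diazoalkane–ketone homologation (Büchner–Curtius–Schlotterbeck/Tiffeneau–Demjanov type) and the Sc–N,N′-dioxide-catalysed desymmetrising Baeyer–Villiger oxidation of 3-substituted cyclobutanones, whereas an enantiotopic-bond-selective carbon insertion with a non-stabilised dialkyldiazomethane has not been described.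

Step 3
Reactants: 5 (4S)-4-[(TBS)oxy]-2,2-dimethylcyclopentan-1-one; 6 N-ethyl-N-nitrosourea
Product: 8 (4R)-4-[(TBS)oxy]-2,2,6-trimethylcyclohexan-1-one (C6 epimers), via diazoethane 7 (not isolated)
Conditions: (i) 6, 40 % aq KOH/Et2O, 0 °C, decant, dry over KOH; (ii) 5, Sc(OTf)3 (10 mol %), CH2Cl2, −78 to −30 °C, slow addition of 7
Reagents that add atoms: none
Why: In this Lewis-acid-catalysed diazoalkane homologation (Tiffeneau–Demjanov-type 1,2-shift, 5→6 ring expansion) the unhindered C5 methylene migrates rather than quaternary C2, the doubly flanked product ketone does not react again, the carbinol centre is untouched (the descriptor changes only through CIP ranking), and the C6 epimers converge in step 4.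

Step 4
Reactants: 8 (4R)-4-[(TBS)oxy]-2,2,6-trimethylcyclohexan-1-one
Product: 10 (4R)-4-[(TBS)oxy]-2,6,6-trimethylcyclohex-1-en-1-yl trifluoromethanesulfonate, via lithium enolate 9 (not isolated)
Conditions: LDA, THF, −78 to 0 °C; PhNTf2, 0 °C to rt
Reagents that add atoms: N-phenylbis(trifluoromethanesulfonimide), O=S(=O)(N(c1ccccc1)S(=O)(=O)C(F)(F)F)C(F)(F)F
Why: C6–H is the only enolisable position, so one tetrasubstituted enolate forms and is O-triflated (McMurry–Scott enol triflation), which erases the C6 stereocentre.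

Step 5
Reactants: 10 (4R)-4-[(TBS)oxy]-2,6,6-trimethylcyclohex-1-en-1-yl trifluoromethanesulfonate
Product: 11 {(4R)-4-[(TBS)oxy]-2,6,6-trimethylcyclohex-1-en-1-yl}methanol
Conditions: Bu3SnCH2OH, Pd(PPh3)4 (10 mol %), LiCl, 1,4-dioxane, 100 °C
Reagents that add atoms: (tributylstannyl)methanol, CCCC[Sn](CCCC)(CCCC)CO
Why: Migita–Kosugi–Stille hydroxymethylation installs C7 in one operation, with LiCl converting Pd–OTf into the transmetalation-competent Pd–Cl and no stereocentre affected.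

Step 6
Reactants: 11 {(4R)-4-[(TBS)oxy]-2,6,6-trimethylcyclohex-1-en-1-yl}methanol
Product: 12 {(1R,4S,6R)-4-[(TBS)oxy]-2,2,6-trimethyl-7-oxabicyclo[4.1.0]heptan-1-yl}methanol (epoxide anti to OTBS)
Conditions: t-BuOOH, Ti(OiPr)4 (20 mol %), D-(−)-diethyl tartrate (25 mol %), 4 Å MS, CH2Cl2, −20 °C
Reagents that add atoms: tert-butyl hydroperoxide, CC(C)(C)OO
Why: In the Katsuki–Sharpless asymmetric epoxidation the D-(−)-tartrate complex delivers oxygen under reagent control to the alkene face anti to the silyl ether, setting both epoxide carbons (5R,6S in carotenoid numbering) at once.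

Step 7
Reactants: 12 {(1R,4S,6R)-4-[(TBS)oxy]-2,2,6-trimethyl-7-oxabicyclo[4.1.0]heptan-1-yl}methanol
Product: 13 (1S,4S,6R)-4-[(TBS)oxy]-2,2,6-trimethyl-7-oxabicyclo[4.1.0]heptane-1-carbaldehyde
Conditions: TPAP (5 mol %), NMO, 4 Å MS, CH2Cl2, rt
Reagents that add atoms: none
Why: The neutral Ley–Griffith oxidation stops at the non-enolisable aldehyde and leaves epoxide and silyl ether intact (the C1 descriptor changes only through CIP ranking).

Step 8
Reactants: 13 (1S,4S,6R)-4-[(TBS)oxy]-2,2,6-trimethyl-7-oxabicyclo[4.1.0]heptane-1-carbaldehyde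
Product: 14 tributyl{(E)-2-[(1S,4S,6R)-4-[(TBS)oxy]-2,2,6-trimethyl-7-oxabicyclo[4.1.0]heptan-1-yl]ethenyl}stannane
Conditions: Bu3SnCHBr2, CrCl2, LiI, THF/DMF, rt, dark
Reagents that add atoms: (dibromomethyl)tributylstannane, CCCC[Sn](CCCC)(CCCC)C(Br)Br
Why: In the Hodgson stannyl variant of the Takai olefination the gem-dichromium reagent adds to the aldehyde and eliminates through the least crowded arrangement, giving the (E)-C7=C8 vinylstannane.

Step 9
Reactants: 15 (2E)-3-methylpent-2-en-4-yn-1-ol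
Product: 16 (2E)-3-methylpent-2-en-4-ynal
Conditions: MnO2, CH2Cl2, rt
Reagents that add atoms: none
Why: Chemoselective MnO2 oxidation of the allylic alcohol keeps the (E)-trisubstituted alkene that becomes both methyl-bearing double bonds of the chain.

Step 10
Reactants: 16 (2E)-3-methylpent-2-en-4-ynal
Product: 17 2-[(1E,3E)-4-methylhexa-1,3-dien-5-yn-1-yl]-4,4,5,5-tetramethyl-1,3,2-dioxaborolane
Conditions: Cl2CHBpin, CrCl2, LiI, THF, rt
Reagents that add atoms: 2-(dichloromethyl)-4,4,5,5-tetramethyl-1,3,2-dioxaborolane, ClC(Cl)B1OC(C)(C)C(C)(C)O1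
Why: The Takai–Utimoto boron olefination gives the new disubstituted alkene with high E selectivity and tolerates the terminal alkyne.

Step 11
Reactants: 16 (2E)-3-methylpent-2-en-4-ynal
Product: 18 (1E,3E)-1-iodo-4-methylhexa-1,3-dien-5-yne
Conditions: CHI3, CrCl2, dioxane/THF (6:1), 0 °C to rt, dark
Reagents that add atoms: iodoform, IC(I)I
Why: Takai iodo-olefination in the dioxane-rich medium maximises the E-vinyl iodide, and the minor Z isomer is removed by chromatography.

Step 12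
Reactants: 10 (4R)-4-[(TBS)oxy]-2,6,6-trimethylcyclohex-1-en-1-yl trifluoromethanesulfonate; 17 2-[(1E,3E)-4-methylhexa-1,3-dien-5-yn-1-yl]-4,4,5,5-tetramethyl-1,3,2-dioxaborolane
Product: 19 2-[(1E,3E)-6-{(4R)-4-[(TBS)oxy]-2,6,6-trimethylcyclohex-1-en-1-yl}-4-methylhexa-1,3-dien-5-yn-1-yl]-4,4,5,5-tetramethyl-1,3,2-dioxaborolane
Conditions: Pd(PPh3)4 (5 mol %), CuI (10 mol %), Et3N, DMF, 50 °C, degassed
Reagents that add atoms: none
Why: The slim copper acetylide reaches the hindered alkenyl–Pd centre in this Sonogashira coupling, while the Bpin group stays inert because no oxygen base activates it.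

Step 13
Reactants: 19 2-[(1E,3E)-6-{(4R)-4-[(TBS)oxy]-2,6,6-trimethylcyclohex-1-en-1-yl}-4-methylhexa-1,3-dien-5-yn-1-yl]-4,4,5,5-tetramethyl-1,3,2-dioxaborolane; 18 (1E,3E)-1-iodo-4-methylhexa-1,3-dien-5-yne
Product: 20 tert-butyl({(1R)-4-[(3E,5E,7E,9E)-3,10-dimethyldodeca-3,5,7,9-tetraene-1,11-diyn-1-yl]-3,5,5-trimethylcyclohex-3-en-1-yl}oxy)dimethylsilane
Conditions: Pd(dppf)Cl2 (5 mol %), aq K3PO4, THF, rt, degassed, dark
Reagents that add atoms: none
Why: The stereoretentive Suzuki–Miyaura dienyl–dienyl coupling forms the central single bond of the all-E tetraene, and at rt without copper or amine the terminal alkyne does not compete.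

Step 14
Reactants: 21 prop-2-ynoic acid
Product: 22 (2E)-2,3-dibromoprop-2-enoic acid (Br atoms trans, C3–Br cis to CO2H)
Conditions: Br2, CHCl3, 0 °C to rt, dark; recrystallise
Reagents that add atoms: bromine, BrBr
Why: Ionic anti-addition of bromine through the bromirenium ion places the two bromines trans, which puts the C3 bromine cis to the carboxyl group as the lactonisation requires.

Step 15
Reactants: 20 tert-butyl({(1R)-4-[(3E,5E,7E,9E)-3,10-dimethyldodeca-3,5,7,9-tetraene-1,11-diyn-1-yl]-3,5,5-trimethylcyclohex-3-en-1-yl}oxy)dimethylsilane; 22 (2E)-2,3-dibromoprop-2-enoic acid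
Product: 24 (5Z)-3-bromo-5-{(2E,4E,6E,8E)-11-[(4R)-4-[(TBS)oxy]-2,6,6-trimethylcyclohex-1-en-1-yl]-2,9-dimethylundeca-2,4,6,8-tetraen-10-yn-1-ylidene}furan-2(5H)-one, via bromoenynoic acid 23 (not isolated)
Conditions: Pd(PPh3)4 (5 mol %), CuI (15 mol %), Et3N, MeCN, rt, dark
Reagents that add atoms: none
Why: In this tandem Sonogashira coupling/5-exo-dig lactonisation the more electrophilic C3–Br reacts first with retention, and anti-addition of carboxylate and proton across the metal-activated alkyne gives the Z-ylidene butenolide while leaving C3–Br of the lactone for step 16.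

Step 16
Reactants: 24 (5Z)-3-bromo-5-{(2E,4E,6E,8E)-11-[(4R)-4-[(TBS)oxy]-2,6,6-trimethylcyclohex-1-en-1-yl]-2,9-dimethylundeca-2,4,6,8-tetraen-10-yn-1-ylidene}furan-2(5H)-one; 14 tributyl{(E)-2-[(1S,4S,6R)-4-[(TBS)oxy]-2,2,6-trimethyl-7-oxabicyclo[4.1.0]heptan-1-yl]ethenyl}stannane
Product: 25 3,3′-bis-O-TBS-pyrrhoxanthinol
Conditions: Pd2(dba)3 (5 mol %), AsPh3 (40 mol %), NMP, rt to 40 °C, dark
Reagents that add atoms: none
Why: The neutral Stille coupling at the electron-poor C3–Br proceeds with retention of the E-vinyl geometry and spares the hindered vinyl epoxide, the lactone and the polyene.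

Step 17
Reactants: 25 3,3′-bis-O-TBS-pyrrhoxanthinol
Product: 26 pyrrhoxanthinol (CNP0180336.1)
Conditions: TBAF/AcOH (1:1), THF, 0 °C to rt, dark
Reagents that add atoms: none
Why: Acetic-acid-buffered fluoride cleaves both secondary silyl ethers near neutrality, avoiding both the acid-induced epoxide-to-furanoid rearrangement and base damage to the ylidene butenolide.

## Compound list
1 | 3-hydroxycyclobutan-1-one | O=C1CC(O)C1 | starting material
2 | 3-[(TBS)oxy]cyclobutan-1-one | O=C1CC(O[Si](C)(C)C(C)(C)C)C1 | intermediate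
3 | acetone hydrazone | CC(C)=NN | starting material
4 | 2-diazopropane (not isolated) | CC(C)=[N+]=[N-] | intermediate
5 | (4S)-4-[(TBS)oxy]-2,2-dimethylcyclopentan-1-one | O=C1C(C)(C)C[C@H](O[Si](C)(C)C(C)(C)C)C1 | intermediate
6 | N-ethyl-N-nitrosourea | CCN(N=O)C(N)=O | starting material
7 | diazoethane (not isolated) | CC=[N+]=[N-] | intermediate
8 | (4R)-4-[(TBS)oxy]-2,2,6-trimethylcyclohexan-1-one, C6 epimers | CC1C(=O)C(C)(C)C[C@H](O[Si](C)(C)C(C)(C)C)C1 | intermediate
9 | lithium (4R)-4-[(TBS)oxy]-2,6,6-trimethylcyclohex-1-en-1-olate (not isolated) | [Li+].CC1=C([O-])C(C)(C)C[C@H](O[Si](C)(C)C(C)(C)C)C1 | intermediate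
10 | (4R)-4-[(TBS)oxy]-2,6,6-trimethylcyclohex-1-en-1-yl trifluoromethanesulfonate | CC1=C(OS(=O)(=O)C(F)(F)F)C(C)(C)C[C@H](O[Si](C)(C)C(C)(C)C)C1 | intermediate
11 | {(4R)-4-[(TBS)oxy]-2,6,6-trimethylcyclohex-1-en-1-yl}methanol | CC1=C(CO)C(C)(C)C[C@H](O[Si](C)(C)C(C)(C)C)C1 | intermediate
12 | {(1R,4S,6R)-4-[(TBS)oxy]-2,2,6-trimethyl-7-oxabicyclo[4.1.0]heptan-1-yl}methanol | OC[C@@]12O[C@]1(C)C[C@@H](O[Si](C)(C)C(C)(C)C)CC2(C)C | intermediate
13 | (1S,4S,6R)-4-[(TBS)oxy]-2,2,6-trimethyl-7-oxabicyclo[4.1.0]heptane-1-carbaldehyde | O=C[C@@]12O[C@]1(C)C[C@@H](O[Si](C)(C)C(C)(C)C)CC2(C)C | intermediate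
14 | tributyl{(E)-2-[(1S,4S,6R)-4-[(TBS)oxy]-2,2,6-trimethyl-7-oxabicyclo[4.1.0]heptan-1-yl]ethenyl}stannane | CCCC[Sn](CCCC)(CCCC)/C=C/[C@@]12O[C@]1(C)C[C@@H](O[Si](C)(C)C(C)(C)C)CC2(C)C | intermediate
15 | (2E)-3-methylpent-2-en-4-yn-1-ol | C#C/C(C)=C/CO | starting material
16 | (2E)-3-methylpent-2-en-4-ynal | C#C/C(C)=C/C=O | intermediate
17 | 2-[(1E,3E)-4-methylhexa-1,3-dien-5-yn-1-yl]-4,4,5,5-tetramethyl-1,3,2-dioxaborolane | C#C/C(C)=C/C=C/B1OC(C)(C)C(C)(C)O1 | intermediate
18 | (1E,3E)-1-iodo-4-methylhexa-1,3-dien-5-yne | C#C/C(C)=C/C=C/I | intermediate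
19 | ring–C≡C–C(Me)=CH–CH=CH–Bpin (all E, 4R, OTBS) | CC1=C(C#C/C(C)=C/C=C/B2OC(C)(C)C(C)(C)O2)C(C)(C)C[C@H](O[Si](C)(C)C(C)(C)C)C1 | intermediate
20 | ring–C≡C–(all-E 3,10-dimethyl tetraene)–C≡CH (R, OTBS) | CC1=C(C#C/C(C)=C/C=C/C=C/C=C(C)/C#C)C(C)(C)C[C@H](O[Si](C)(C)C(C)(C)C)C1 | intermediate
21 | prop-2-ynoic acid | C#CC(=O)O | starting material
22 | (2E)-2,3-dibromoprop-2-enoic acid | Br/C=C(/Br)C(=O)O | intermediate
23 | (2E)-2-bromo-2-en-4-ynoic acid from C3-alkynylation of 22 by 20, alkynyl cis to CO2H (not isolated) | CC1=C(C#C/C(C)=C/C=C/C=C/C=C(C)/C#C/C=C(/Br)C(=O)O)C(C)(C)C[C@H](O[Si](C)(C)C(C)(C)C)C1 | intermediate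
24 | (5Z)-3-bromo-5-ylidenefuran-2(5H)-one carrying the full left half (OTBS) | CC1=C(C#C/C(C)=C/C=C/C=C/C=C(C)/C=C2C=C(Br)C(=O)O/2)C(C)(C)C[C@H](O[Si](C)(C)C(C)(C)C)C1 | intermediate
25 | 3,3′-bis-O-TBS-pyrrhoxanthinol | CC1=C(C#C/C(C)=C/C=C/C=C/C=C(C)/C=C2C=C(/C=C/[C@@]34O[C@]3(C)C[C@@H](O[Si](C)(C)C(C)(C)C)CC4(C)C)C(=O)O/2)C(C)(C)C[C@H](O[Si](C)(C)C(C)(C)C)C1 | intermediate
26 | pyrrhoxanthinol, (3S,5R,6S,3′R), all-E chain, Z-ylidene | CC1=C(C#C/C(C)=C/C=C/C=C/C=C(C)/C=C2C=C(/C=C/[C@@]34O[C@]3(C)C[C@@H](O)CC4(C)C)C(=O)O/2)C(C)(C)C[C@H](O)C1 | target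

## Step count
- Total: 17 steps.
- Longest linear sequence: 10 steps (steps 1–8, 16, 17).

## Three steps most likely to fail

**Step 2 (the proposed new step).**
- Risks: low ee, spiro-epoxide formation, or an uncatalysed background reaction.
- Fallback, known chemistry only, sets out from 2 and returns at 5. The insertion of 4 is run with achiral Sc(OTf)3 to give racemic 4-[(TBS)oxy]-2,2-dimethylcyclopentan-1-one F1. DBU eliminates silanol from it to give 5,5-dimethylcyclopent-2-en-1-one F2. The stereocentre is then set by Cu(I)/chiral ferrocenyl-bisphosphine-catalysed conjugate borylation with B2pin2 (NaOt-Bu, MeOH), giving (4S)-2,2-dimethyl-4-(4,4,5,5-tetramethyl-1,3,2-dioxaborolan-2-yl)cyclopentan-1-one F3. NaBO3 oxidation with retention gives (4S)-4-hydroxy-2,2-dimethylcyclopentan-1-one F4, and TBSCl/imidazole rejoins the route at 5.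

**Step 3.**
- Risks: sluggish addition of diazoethane to the α-quaternary cyclopentanone, or Lewis-acid-induced loss of the β-silyloxy group.
- Fallback sets out from 5 and returns at 8, avoiding any carbonyl addition. Soft enolisation (TMSOTf, Et3N) gives the only possible trimethylsilyl enol ether of 5 (C1=C5) F5. Furukawa cyclopropanation with Et2Zn/CH3CHI2 gives 4-[(TBS)oxy]-2,2,6-trimethyl-1-[(trimethylsilyl)oxy]bicyclo[3.1.0]hexane F6. Saegusa-type FeCl3 oxidation cleaves the ring-fusion bond by β-scission to the ring-expanded 5-chloro-4-[(TBS)oxy]-2,2,6-trimethylcyclohexan-1-one F7. NaOAc/MeOH removes HCl to give (4S)-4-[(TBS)oxy]-2,6,6-trimethylcyclohex-2-en-1-one F8, and H2 over Pd/C in EtOAc returns to 8.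

**Step 5.**
- Risk: slow sp3 transmetalation onto the very hindered alkenyl–Pd species, leading to triflate reduction.
- Fallback sets out from 10 and returns at 11, bringing C7 in as carbon monoxide. Pd(OAc)2/dppf, CO (1 atm), MeOH, Et3N in DMF at 60 °C gives methyl (4R)-4-[(TBS)oxy]-2,6,6-trimethylcyclohex-1-ene-1-carboxylate F9. DIBAL-H (CH2Cl2, −78 °C) reduces it to 11.

## Further compounds
F1 | step 2 | racemic 4-[(TBS)oxy]-2,2-dimethylcyclopentan-1-one | O=C1C(C)(C)CC(O[Si](C)(C)C(C)(C)C)C1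
F2 | step 2 | 5,5-dimethylcyclopent-2-en-1-one | O=C1C=CCC1(C)C
F3 | step 2 | (4S)-2,2-dimethyl-4-(4,4,5,5-tetramethyl-1,3,2-dioxaborolan-2-yl)cyclopentan-1-one | O=C1C(C)(C)C[C@H](B2OC(C)(C)C(C)(C)O2)C1
F4 | step 2 | (4S)-4-hydroxy-2,2-dimethylcyclopentan-1-one | O=C1C(C)(C)C[C@H](O)C1
F5 | step 3 | trimethylsilyl enol ether of 5 (C1=C5) | CC1(C)C[C@H](O[Si](C)(C)C(C)(C)C)C=C1O[Si](C)(C)C
F6 | step 3 | 4-[(TBS)oxy]-2,2,6-trimethyl-1-[(trimethylsilyl)oxy]bicyclo[3.1.0]hexane | CC1C2[C@@H](O[Si](C)(C)C(C)(C)C)CC(C)(C)C12O[Si](C)(C)C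
F7 | step 3 | 5-chloro-4-[(TBS)oxy]-2,2,6-trimethylcyclohexan-1-one | CC1C(Cl)[C@@H](O[Si](C)(C)C(C)(C)C)CC(C)(C)C1=O
F8 | step 3 | (4S)-4-[(TBS)oxy]-2,6,6-trimethylcyclohex-2-en-1-one | CC1=C[C@@H](O[Si](C)(C)C(C)(C)C)CC(C)(C)C1=O
F9 | step 5 | methyl (4R)-4-[(TBS)oxy]-2,6,6-trimethylcyclohex-1-ene-1-carboxylate | CC1=C(C(=O)OC)C(C)(C)C[C@H](O[Si](C)(C)C(C)(C)C)C1
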